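Per day, the north-west run lost 1.18 M/d of c(solid substrate), read from its first point.

- north-west: solid substrate 1 M; run made earlier
- flask: solid substrate 0.50 M; time 15 d
north-west run (percent of the solid substrate charged)

| time / d | isomer of the product A / % | target / % | solid substrate / % |
|---|---|---|---|
| 0.417 | 11.8 | 17.9 | 50.6 |
| 1.04 | 27.3 | 43.7 | 0 |
| 2.00 | 27.0 | 45.0 | 0 |
| 3.00 | 26.1 | 43.7 | 0.3 |
| 5.00 | 27.0 | 45.3 | 1.0 |

(standard deviation of a reading: 0.5 percentage points)
- solid substrate is a solid; its amount is given per volume of the solution
- at the start none of the solid substrate is in solution
* share of isomer of the product A in isomer of the product A plus target at 2.0 h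
* share of isomer of the product A in isomer of the product A plus target at 15 d
* which of isomer of the product A and target there is more of at 15 d

At that constant rate the flask's charge clears in 0.422 d. The turnover count, the elapsed time divided by the clearing time of that flask's charge, is 35.5 at 15 d, far past clearing. The north-west run reached a count of 2.37 at 2.00 d and 5.92 at 5.00 d, and its share stayed flat between them. Pooled, those last three readings give an isomer share of 37.4%, so target leads.

At 2.0 h the flask's count is 0.197, below any reading. The earliest north-west share, 39.7%, rests on small amounts, so this reckoning commits to the plateau at both times, less firmly at 2.0 h.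

The weak link is the constant rate. A first-order loss with life 0.612 d would leave 18.3% at 1.04 d, but the reading is 0%. The constant rate stands.

The forecast gives 38.5% and 37.5% with target ahead, higher than this reckoning at 2.0 h, and holds that “the ratio looks kinetic”.

The flask gives 37.1% at 2.0 h and 37.1% at 15 d, with target at 45.2% and isomer of the product A at 26.7%.

    solid substrate ⇌ starting material, rate k1*(cs1 - [starting material]) while solid is left; crystals form when [starting material] > cs1 (solubility = 0.330 M, k = 5.50 × 10⁻⁵ /s)
    starting material ⇌ isomer of the product A (K = 3.90, k = 5.20 × 10⁻⁵ /s)
    starting material ⇌ target (K = 6.60, k = 1.10 × 10⁻⁴ /s)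
    target ⇌ isomer of the product B (K = 0.470, k = 1.50 × 10⁻⁴ /s)

At a count of 35.5, the flask's share equals the equilibrium value 37.1% set by the constants, which is thermodynamic control. Solid substrate in the flask stands at 0% by 1.50 d. The neighbouring flask, charged with 0.20 M, clears in 0.169 d by the same reckoning, so its count at 15 d stands far above 1. Its share is 37.1% at 2.0 h and 37.1% at 15 d. It ends with target at 45.2% and isomer of the product A at 26.7%.

(The readings are calculated from invented constants; scatter was added.)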